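**Strategy**

With the seven-carbon chain numbered from the arylethyl terminus (C1) to the aryl-bearing carbon (C7), the oxane oxygen links C3 and C7 and the hydroxyl sits on C5; the ring is cut at C3–C4. Since the C1–C2 arm on C3 ends at an arene, C1 can be carried as an aryl ketone and C2=C3 as an enol ether of the C7 oxygen. A primary C4 radical then closes the oxane 6-exo at C3, creating C3–C4 and the C3 stereocentre cis to C7 in one operation. The precursor is a syn C5-silyloxy/C7-oxy chain bearing iodine on C4 and an (E)-3-aryl-3-oxopropenyl ether on the C7 oxygen; iodine is introduced last.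

Key step: step 10

Remark: chlorine is kept at C4 until the enol ether exists and is exchanged for iodine only then, because a 4-iodo-1-ol could close to an oxolane or alkylate the phosphine catalyst; the (R)-chlorohydrin ester supplies C5 and the CBS reduction sets C7 (S), which together give the 5,7-syn pattern of the (2S,4S,6S)-oxane target.

**Route**

Step 1
Reactants: 1 ethyl (R)-4-chloro-3-hydroxybutanoate
Product: 2 ethyl (3R)-3-[(tert-butyldimethylsilyl)oxy]-4-chlorobutanoate
Conditions: TBSCl, imidazole, DMF, 0 °C → rt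
Reagents that add atoms: tert-butyldimethylsilyl chloride, CC(C)(C)[Si](C)(C)Cl
Why: Imidazole-promoted silylation of the secondary alcohol (Corey protocol) is mild enough to leave the chlorohydrin ester intact, and the stereocentre is not touched.

Step 2
Reactants: 2 ethyl (3R)-3-[(tert-butyldimethylsilyl)oxy]-4-chlorobutanoate
Product: 3 (3R)-3-[(tert-butyldimethylsilyl)oxy]-4-chloro-N-methoxy-N-methylbutanamide
Conditions: MeNH(OMe)·HCl, i-PrMgCl, THF, −20 → −10 °C
Reagents that add atoms: N,O-dimethylhydroxylamine hydrochloride, CNOC.Cl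
Why: Direct aminolysis of the ester by the chloromagnesium amide of N,O-dimethylhydroxylamine (Weinreb amide formation) proceeds at low temperature without β-elimination of the silyloxy group or attack at the primary chloride.

Step 3
Reactants: 4 4-bromo-2-methoxyphenol
Product: 5 1-(benzyloxy)-4-bromo-2-methoxybenzene
Conditions: BnBr, K2CO3, DMF, rt
Reagents that add atoms: benzyl bromide, BrCc1ccccc1
Why: Williamson etherification of the phenoxide with benzyl bromide masks the phenol for the organomagnesium chemistry that follows.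

Step 4
Reactants: 5 1-(benzyloxy)-4-bromo-2-methoxybenzene; 3 (3R)-3-[(tert-butyldimethylsilyl)oxy]-4-chloro-N-methoxy-N-methylbutanamide
Product: 7 (3R)-1-[4-(benzyloxy)-3-methoxyphenyl]-3-[(tert-butyldimethylsilyl)oxy]-4-chlorobutan-1-one, via [4-(benzyloxy)-3-methoxyphenyl]magnesium bromide 6 (not isolated)
Conditions: Mg, cat. I2, THF, 45 °C; then 3, THF, 0 °C → rt; aq. NH4Cl
Reagents that add atoms: none
Why: Magnesium insertion gives the aryl Grignard reagent, whose addition to the Weinreb amide stops at the chelated tetrahedral adduct and releases the ketone only on work-up (Weinreb ketone synthesis), while the primary chloride and the silyl ether are inert to the arylmagnesium species.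

Step 5
Reactants: 7 (3R)-1-[4-(benzyloxy)-3-methoxyphenyl]-3-[(tert-butyldimethylsilyl)oxy]-4-chlorobutan-1-one
Product: 8 (1S,3R)-1-[4-(benzyloxy)-3-methoxyphenyl]-3-[(tert-butyldimethylsilyl)oxy]-4-chlorobutan-1-ol (1,3-syn)
Conditions: (R)-2-methyl-CBS-oxazaborolidine (0.2 equiv), BH3·SMe2, THF, −20 °C; MeOH quench
Reagents that add atoms: none
Why: Corey–Bakshi–Shibata reduction in which the aryl group acts as the large substituent, so that the (R)-oxazaborolidine should deliver hydride to the face that gives the (S)-benzylic carbinol, 1,3-syn to the silyloxy group, under reagent control.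

Step 6
Reactants: 9 4-(benzyloxy)-3-methoxybenzaldehyde (O-benzylvanillin); 10 ethynylmagnesium bromide
Product: 11 1-[4-(benzyloxy)-3-methoxyphenyl]prop-2-yn-1-ol (racemic)
Conditions: THF, 0 °C; aq. NH4Cl
Reagents that add atoms: none
Why: 1,2-Addition of the alkynyl Grignard reagent to the aromatic aldehyde gives the propargylic alcohol, whose configuration is irrelevant because the carbinol is oxidised next.

Step 7
Reactants: 11 1-[4-(benzyloxy)-3-methoxyphenyl]prop-2-yn-1-ol
Product: 12 1-[4-(benzyloxy)-3-methoxyphenyl]prop-2-yn-1-one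
Conditions: activated MnO2, CH2Cl2, rt
Reagents that add atoms: none
Why: Manganese dioxide oxidation of a benzylic and propargylic alcohol is selective and neutral, so the base-sensitive terminal ynone should be obtained without conjugate addition.

Step 8
Reactants: 8 (1S,3R)-1-[4-(benzyloxy)-3-methoxyphenyl]-3-[(tert-butyldimethylsilyl)oxy]-4-chlorobutan-1-ol; 12 1-[4-(benzyloxy)-3-methoxyphenyl]prop-2-yn-1-one
Product: 13 (2E)-1-[4-(benzyloxy)-3-methoxyphenyl]-3-{(1S,3R)-1-[4-(benzyloxy)-3-methoxyphenyl]-3-[(tert-butyldimethylsilyl)oxy]-4-chlorobutoxy}prop-2-en-1-one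
Conditions: PMe3 (0.1 equiv), CH2Cl2, 0 °C → rt
Reagents that add atoms: none
Why: Phosphine-catalysed oxa-Michael (conjugate) addition of an alcohol to an ynone gives the thermodynamically favoured (E)-β-alkoxy enone; the primary chloride is too unreactive to alkylate the catalyst or to be displaced by the transient alkoxide, and no stereocentre is involved.

Step 9
Reactants: 13 (2E)-1-[4-(benzyloxy)-3-methoxyphenyl]-3-{(1S,3R)-1-[4-(benzyloxy)-3-methoxyphenyl]-3-[(tert-butyldimethylsilyl)oxy]-4-chlorobutoxy}prop-2-en-1-one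
Product: 14 (2E)-1-[4-(benzyloxy)-3-methoxyphenyl]-3-{(1S,3R)-1-[4-(benzyloxy)-3-methoxyphenyl]-3-[(tert-butyldimethylsilyl)oxy]-4-iodobutoxy}prop-2-en-1-one
Conditions: NaI (10 equiv), NaHCO3, 2-butanone, reflux, dark
Reagents that add atoms: sodium iodide, [Na+].[I-]
Why: Finkelstein exchange (SN2 at the primary C4, driven by precipitation of sodium chloride) under neutral buffered conditions installs the radical leaving group last, without touching the C5 and C7 stereocentres.

Step 10
Reactants: 14 (2E)-1-[4-(benzyloxy)-3-methoxyphenyl]-3-{(1S,3R)-1-[4-(benzyloxy)-3-methoxyphenyl]-3-[(tert-butyldimethylsilyl)oxy]-4-iodobutoxy}prop-2-en-1-one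
Product: 15 1-[4-(benzyloxy)-3-methoxyphenyl]-2-[(2R,4S,6S)-6-[4-(benzyloxy)-3-methoxyphenyl]-4-[(tert-butyldimethylsilyl)oxy]oxan-2-yl]ethan-1-one (2,6-cis; 4-silyloxy trans to both, axial)
Conditions: Bu3SnH (1.5 equiv, syringe pump), AIBN (0.2 equiv), toluene (0.01 M), 85 °C
Reagents that add atoms: none
Why: The tributylstannyl radical abstracts iodine from C4, the nucleophilic primary radical adds to the electron-poor β-carbon C3 of the vinylogous ester, and the resulting α-keto radical at C2 takes hydrogen from the stannane, which carries the chain. The closest known reaction type is the tin-hydride cyclisation of β-alkoxyacrylates and β-alkoxyvinyl ketones to 2,6-cis-oxanes. The oxane ring closes in the 6-exo-trig mode through formation of C3–C4. The new C3 stereocentre is controlled by a chair-like transition state in which the C7 aryl group is equatorial and the extended s-trans enone is pseudo-equatorial, which places the C3 arm cis to the C7 aryl and leaves the C5 silyloxy group axial. The step needs ring closure to outrun hydrogen transfer to the C4 radical and tin attack on the enone, and cis to win over trans closure; fast iodine abstraction, the strongly activated acceptor, slow stannane addition at high dilution and the large equatorial preference of the C7 aryl should secure this.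

Step 11
Reactants: 15 1-[4-(benzyloxy)-3-methoxyphenyl]-2-[(2R,4S,6S)-6-[4-(benzyloxy)-3-methoxyphenyl]-4-[(tert-butyldimethylsilyl)oxy]oxan-2-yl]ethan-1-one
Product: 16 N'-{1-[4-(benzyloxy)-3-methoxyphenyl]-2-[(2S,4S,6S)-6-[4-(benzyloxy)-3-methoxyphenyl]-4-[(tert-butyldimethylsilyl)oxy]oxan-2-yl]ethylidene}-4-methylbenzenesulfonohydrazide
Conditions: TsNHNH2, cat. AcOH, EtOH, 60 °C
Reagents that add atoms: p-toluenesulfonyl hydrazide, Cc1ccc(cc1)S(=O)(=O)NN
Why: Acid-catalysed condensation of the ketone with the sulfonyl hydrazide gives the tosylhydrazone under conditions mild enough to avoid β-elimination of the ring oxygen.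

Step 12
Reactants: 16 N'-{1-[4-(benzyloxy)-3-methoxyphenyl]-2-[(2S,4S,6S)-6-[4-(benzyloxy)-3-methoxyphenyl]-4-[(tert-butyldimethylsilyl)oxy]oxan-2-yl]ethylidene}-4-methylbenzenesulfonohydrazide
Product: 19 {[(2S,4S,6S)-2-[4-(benzyloxy)-3-methoxyphenyl]-6-{2-[4-(benzyloxy)-3-methoxyphenyl]ethyl}oxan-4-yl]oxy}(tert-butyl)dimethylsilane, via N-catecholboryl tosylhydrazine adduct 17 (not isolated), via C1 monoalkyl diazene 18 (not isolated)
Conditions: catecholborane, CHCl3, 0 °C → rt; then NaOAc·3H2O, reflux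
Reagents that add atoms: none
Why: Kabalka variant of the Caglioti tosylhydrazone reduction: hydroboration of the C=N bond by catecholborane, then acetate-induced loss of sulfinate to the alkyl diazene, which extrudes nitrogen to leave the C1 methylene without strong acid or base reaching the ring stereocentres.

Step 13
Reactants: 19 {[(2S,4S,6S)-2-[4-(benzyloxy)-3-methoxyphenyl]-6-{2-[4-(benzyloxy)-3-methoxyphenyl]ethyl}oxan-4-yl]oxy}(tert-butyl)dimethylsilane
Product: 20 (2S,4S,6S)-2-[4-(benzyloxy)-3-methoxyphenyl]-6-{2-[4-(benzyloxy)-3-methoxyphenyl]ethyl}oxan-4-ol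
Conditions: TBAF, THF, rt → 40 °C
Reagents that add atoms: none
Why: Fluoride-induced desilylation of the secondary silyl ether, driven by the Si–F bond, frees the C5 hydroxyl with retention because the C–O bond is not broken.

Step 14
Reactants: 20 (2S,4S,6S)-2-[4-(benzyloxy)-3-methoxyphenyl]-6-{2-[4-(benzyloxy)-3-methoxyphenyl]ethyl}oxan-4-ol
Product: 21 (2S,4S,6S)-2-(4-hydroxy-3-methoxyphenyl)-6-[2-(4-hydroxy-3-methoxyphenyl)ethyl]oxan-4-ol (target)
Conditions: H2 (1 atm), 10% Pd/C, EtOAc, rt
Reagents that add atoms: none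
Why: Palladium-catalysed hydrogenolysis of the two aryl benzyl ethers under neutral conditions is much faster than cleavage of the cyclic benzylic C7–O bond, so the reaction should be stopped as soon as both phenols are free.

**Compound list**

The descriptor at the ring carbon that carries the side arm is R in 15 and S in 16–21 only because the substituent priorities change; the geometry is the same throughout.

1 | ethyl (R)-4-chloro-3-hydroxybutanoate | ClC[C@H](O)CC(=O)OCC | starting material
2 | ethyl (3R)-3-[(tert-butyldimethylsilyl)oxy]-4-chlorobutanoate | ClC[C@H](O[Si](C)(C)C(C)(C)C)CC(=O)OCC | intermediate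
3 | (3R)-3-[(tert-butyldimethylsilyl)oxy]-4-chloro-N-methoxy-N-methylbutanamide | ClC[C@H](O[Si](C)(C)C(C)(C)C)CC(=O)N(C)OC | intermediate
4 | 4-bromo-2-methoxyphenol | COc1cc(Br)ccc1O | starting material
5 | 1-(benzyloxy)-4-bromo-2-methoxybenzene | COc1cc(Br)ccc1OCc1ccccc1 | intermediate
6 | [4-(benzyloxy)-3-methoxyphenyl]magnesium bromide | COc1cc([Mg]Br)ccc1OCc1ccccc1 | intermediate
7 | (3R)-1-[4-(benzyloxy)-3-methoxyphenyl]-3-[(tert-butyldimethylsilyl)oxy]-4-chlorobutan-1-one | ClC[C@H](O[Si](C)(C)C(C)(C)C)CC(=O)c1ccc(OCc2ccccc2)c(OC)c1 | intermediate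
8 | (1S,3R)-1-[4-(benzyloxy)-3-methoxyphenyl]-3-[(tert-butyldimethylsilyl)oxy]-4-chlorobutan-1-ol | ClC[C@H](O[Si](C)(C)C(C)(C)C)C[C@H](O)c1ccc(OCc2ccccc2)c(OC)c1 | intermediate
9 | 4-(benzyloxy)-3-methoxybenzaldehyde | COc1cc(C=O)ccc1OCc1ccccc1 | starting material
10 | ethynylmagnesium bromide | C#C[Mg]Br | starting material
11 | 1-[4-(benzyloxy)-3-methoxyphenyl]prop-2-yn-1-ol (racemic) | C#CC(O)c1ccc(OCc2ccccc2)c(OC)c1 | intermediate
12 | 1-[4-(benzyloxy)-3-methoxyphenyl]prop-2-yn-1-one | C#CC(=O)c1ccc(OCc2ccccc2)c(OC)c1 | intermediate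
13 | (2E)-1-[4-(benzyloxy)-3-methoxyphenyl]-3-{(1S,3R)-1-[4-(benzyloxy)-3-methoxyphenyl]-3-[(tert-butyldimethylsilyl)oxy]-4-chlorobutoxy}prop-2-en-1-one | ClC[C@H](O[Si](C)(C)C(C)(C)C)C[C@H](O/C=C/C(=O)c1ccc(OCc2ccccc2)c(OC)c1)c1ccc(OCc2ccccc2)c(OC)c1 | intermediate
14 | (2E)-1-[4-(benzyloxy)-3-methoxyphenyl]-3-{(1S,3R)-1-[4-(benzyloxy)-3-methoxyphenyl]-3-[(tert-butyldimethylsilyl)oxy]-4-iodobutoxy}prop-2-en-1-one | IC[C@H](O[Si](C)(C)C(C)(C)C)C[C@H](O/C=C/C(=O)c1ccc(OCc2ccccc2)c(OC)c1)c1ccc(OCc2ccccc2)c(OC)c1 | intermediate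
15 | 1-[4-(benzyloxy)-3-methoxyphenyl]-2-[(2R,4S,6S)-6-[4-(benzyloxy)-3-methoxyphenyl]-4-[(tert-butyldimethylsilyl)oxy]oxan-2-yl]ethan-1-one | O=C(C[C@H]2C[C@H](O[Si](C)(C)C(C)(C)C)C[C@@H](c3ccc(OCc4ccccc4)c(OC)c3)O2)c1ccc(OCc2ccccc2)c(OC)c1 | intermediate
16 | N'-{1-[4-(benzyloxy)-3-methoxyphenyl]-2-[(2S,4S,6S)-6-[4-(benzyloxy)-3-methoxyphenyl]-4-[(tert-butyldimethylsilyl)oxy]oxan-2-yl]ethylidene}-4-methylbenzenesulfonohydrazide | Cc1ccc(cc1)S(=O)(=O)NN=C(C[C@H]2C[C@H](O[Si](C)(C)C(C)(C)C)C[C@@H](c3ccc(OCc4ccccc4)c(OC)c3)O2)c1ccc(OCc2ccccc2)c(OC)c1 | intermediate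
17 | adduct of 16 with catecholborane: H on C1, 1,3,2-benzodioxaborol-2-yl on the adjacent nitrogen, N'-tosyl retained (C1 epimers) | Cc1ccc(cc1)S(=O)(=O)NN(B1Oc2ccccc2O1)C(C[C@H]2C[C@H](O[Si](C)(C)C(C)(C)C)C[C@@H](c3ccc(OCc4ccccc4)c(OC)c3)O2)c1ccc(OCc2ccccc2)c(OC)c1 | intermediate
18 | C1 monoalkyl diazene (HN=N– on C1, C1 epimers) formed from 17 by loss of sulfinate | N=NC(C[C@H]2C[C@H](O[Si](C)(C)C(C)(C)C)C[C@@H](c3ccc(OCc4ccccc4)c(OC)c3)O2)c1ccc(OCc2ccccc2)c(OC)c1 | intermediate
19 | {[(2S,4S,6S)-2-[4-(benzyloxy)-3-methoxyphenyl]-6-{2-[4-(benzyloxy)-3-methoxyphenyl]ethyl}oxan-4-yl]oxy}(tert-butyl)dimethylsilane | COc1cc(CC[C@H]2C[C@H](O[Si](C)(C)C(C)(C)C)C[C@@H](c3ccc(OCc4ccccc4)c(OC)c3)O2)ccc1OCc1ccccc1 | intermediate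
20 | (2S,4S,6S)-2-[4-(benzyloxy)-3-methoxyphenyl]-6-{2-[4-(benzyloxy)-3-methoxyphenyl]ethyl}oxan-4-ol | COc1cc(CC[C@H]2C[C@H](O)C[C@@H](c3ccc(OCc4ccccc4)c(OC)c3)O2)ccc1OCc1ccccc1 | intermediate
21 | (2S,4S,6S)-2-(4-hydroxy-3-methoxyphenyl)-6-[2-(4-hydroxy-3-methoxyphenyl)ethyl]oxan-4-ol | COc1cc(CC[C@H]2C[C@H](O)C[C@@H](c3ccc(O)c(OC)c3)O2)ccc1O | target

**Step count and risks**

Total step count: 14. Longest linear sequence: 11 steps (1, 2, 4, 5, 8, 9, 10, 11, 12, 13, 14, from compound 1); steps 3 and 6–7 are side branches.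

Steps most likely to fail:

1. Step 10 (key step). Tin-centred radicals could add to the aryl enone (hydrostannation), hydrogen could be transferred to the C4 radical before the ring closes, and the axial silyloxy group could weaken the chair preference. The fallback moves the aryl ketone out of the radical step and uses the acrylate acceptor, which is inert to tin radicals. It sets out from 8. Addition of 8 to ethyl propiolate (N-methylmorpholine, CH2Cl2) would give the chloro β-alkoxyacrylate F1. Halide exchange (NaI, 2-butanone, reflux) would give the iodo β-alkoxyacrylate F2. Cyclisation with Bu3SnH/AIBN would give the cis-2,6-oxan-2-ylacetic ester F3. Aminolysis (MeNH(OMe)·HCl, i-PrMgCl) would give the oxanyl Weinreb amide F4. Addition of the Grignard reagent 6 then forms the C1–aryl bond and comes back to the route at 15.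

2. Step 9. Substitution at the β-branched, β-oxygenated C4 is slow, and prolonged heating could degrade the vinylogous ester, for example by ionisation of the electron-rich benzylic C7–O bond. The fallback makes the exchange before that function exists. It sets out from 7. Treatment with NaI in refluxing 2-butanone would give the iodo ketone F5. CBS reduction as in step 5 would give the syn iodo alcohol F6. Addition of F6 to ynone 12 under N-methylmorpholine catalysis (a tertiary amine in place of the alkylatable phosphine, at 0 °C) comes back to the route at 14.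

3. Step 12 (together with its hydrazone precursor in step 11). Hydride transfer to the electron-rich aryl hydrazone could remain incomplete, or the ring oxygen could be lost by β-elimination during hydrazone formation or diazene breakdown. The fallback removes the C1 oxygen by a radical route. It sets out from 15. NaBH4 in MeOH would give the C1 carbinol F7. Phenyl chlorothionoformate, pyridine and DMAP would give the O-phenyl thionocarbonate F8. Barton–McCombie deoxygenation (Bu3SnH, AIBN, toluene, 80 °C) through the benzylic radical comes back to the route at 19.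

**Further compounds**

F1 | step 10 | ethyl (2E)-3-{(1S,3R)-1-[4-(benzyloxy)-3-methoxyphenyl]-3-[(tert-butyldimethylsilyl)oxy]-4-chlorobutoxy}prop-2-enoate | ClC[C@H](O[Si](C)(C)C(C)(C)C)C[C@H](O/C=C/C(=O)OCC)c1ccc(OCc2ccccc2)c(OC)c1
F2 | step 10 | ethyl (2E)-3-{(1S,3R)-1-[4-(benzyloxy)-3-methoxyphenyl]-3-[(tert-butyldimethylsilyl)oxy]-4-iodobutoxy}prop-2-enoate | IC[C@H](O[Si](C)(C)C(C)(C)C)C[C@H](O/C=C/C(=O)OCC)c1ccc(OCc2ccccc2)c(OC)c1
F3 | step 10 | ethyl 2-[(2R,4S,6S)-6-[4-(benzyloxy)-3-methoxyphenyl]-4-[(tert-butyldimethylsilyl)oxy]oxan-2-yl]acetate | CCOC(=O)C[C@H]1C[C@H](O[Si](C)(C)C(C)(C)C)C[C@@H](c2ccc(OCc3ccccc3)c(OC)c2)O1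
F4 | step 10 | 2-[(2R,4S,6S)-6-[4-(benzyloxy)-3-methoxyphenyl]-4-[(tert-butyldimethylsilyl)oxy]oxan-2-yl]-N-methoxy-N-methylacetamide | CON(C)C(=O)C[C@H]1C[C@H](O[Si](C)(C)C(C)(C)C)C[C@@H](c2ccc(OCc3ccccc3)c(OC)c2)O1
F5 | step 9 | (3R)-1-[4-(benzyloxy)-3-methoxyphenyl]-3-[(tert-butyldimethylsilyl)oxy]-4-iodobutan-1-one | IC[C@H](O[Si](C)(C)C(C)(C)C)CC(=O)c1ccc(OCc2ccccc2)c(OC)c1
F6 | step 9 | (1S,3R)-1-[4-(benzyloxy)-3-methoxyphenyl]-3-[(tert-butyldimethylsilyl)oxy]-4-iodobutan-1-ol | IC[C@H](O[Si](C)(C)C(C)(C)C)C[C@H](O)c1ccc(OCc2ccccc2)c(OC)c1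
F7 | step 12 | C1 carbinol of 15 (both C1 epimers, ring unchanged): 1-[4-(benzyloxy)-3-methoxyphenyl]-2-[6-[4-(benzyloxy)-3-methoxyphenyl]-4-[(tert-butyldimethylsilyl)oxy]oxan-2-yl]ethan-1-ol | OC(C[C@H]1C[C@H](O[Si](C)(C)C(C)(C)C)C[C@@H](c2ccc(OCc3ccccc3)c(OC)c2)O1)c1ccc(OCc2ccccc2)c(OC)c1
F8 | step 12 | O-phenyl thionocarbonate of F7 (both C1 epimers) | S=C(Oc1ccccc1)OC(C[C@H]1C[C@H](O[Si](C)(C)C(C)(C)C)C[C@@H](c2ccc(OCc3ccccc3)c(OC)c2)O1)c1ccc(OCc2ccccc2)c(OC)c1
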